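## Structural features

The target is a trans-3,4-dibenzyl-γ-butyrolactone (oxolan-2-one, C3 S, C4 S) in which each benzyl arene is a 4-hydroxy-3-methoxyphenyl ring that carries one further phenylpropanoid unit at C5. On ring B (the arene of the benzyl group at lactone C3) this unit is closed onto the phenol oxygen as a trans-2-aryl-3-hydroxymethyl-2,3-dihydrobenzofuran (C2 R, C3 S). On ring A (the arene of the benzyl group at lactone C4) it is open: a 2-arylpropane-1,3-diol arm whose benzylic carbinol C7 (S) stands next to C8 (S), the carbon bearing ring A and CH2OH, in an anti relationship. The six stereocentres thus form three vicinal pairs (lactone C3/C4, dihydrofuran C2/C3, arm C7/C8) separated by CH2–arene spacers, so no pair can steer another and each needs its own source of chirality. Arm and dihydrofuran have the same configuration at the arene-bound carbon and the opposite one at the oxygen-bound benzylic carbon, so the two units are related by ring closure with inversion. The fragile sites are the two para-oxygenated benzylic C–O bonds (C7–OH and C2–O1), which ionise in acid, can eliminate to quinone methides once the para phenol is free in base, and can be hydrogenolysed; the lactone with its epimerisable C3; and three electron-rich phenols. The real difficulty is therefore the absolute control of three remote stereo-pairs in a molecule that tolerates neither strong acid nor strong base late on, not the carbon skeleton. The key step uses the dihydrofuran of ring B: C3 is bonded to arene carbon C3a and C2 lies between O1 and the guaiacyl ring, so in an open precursor the C2–H is a benzylic ether C–H activated from both sides and held five atoms from the α-carbon of an arylacetate on ring B.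

## Logic of the disconnections

32 ⇒ 31 ⇒ 30. Three phenolic O–CH2Ph bonds are cut first, then three O–Si bonds (one triisopropylsilyl ether, one di-tert-butylsilylene). Phenols need a group that survives carbenoid, enolate, hydride and fluoride chemistry; the alcohols need one that leaves under buffered fluoride, since acid would ionise C7–O and C2–O. Nothing is gained in skeleton, but the end-game is fixed as two near-neutral operations. The demand is that silicon leaves while the phenols are still capped, and that hydrogenolysis stops at the phenolic benzyl ethers.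

30 ⇒ 29 + 14. The bond between lactone C3 and the benzylic CH2 of ring B is cut. This central cut gives two halves of similar size, each holding one stereo-pair, and lets the C4 substituent of 29 set C3. The forward step must be a trans-selective enolate alkylation, and the electrophile must carry no acidic hydrogen, so the dihydrofuran ester has to be reduced and masked before 14 is made.

14 ⇒ 13 ⇒ 12 ⇒ 11. C–Br goes back to C–OH and the silyl groups are exchanged. The two primary alcohols of the ring B half must be told apart, which requires the benzylic oxygen to carry the more labile silyl group from the outset. For that reason the benzylic silyl ether is tert-butyldimethylsilyl rather than the more robust triisopropylsilyl group, which would be the last silyl ether to leave; the triisopropylsilyl group goes on the C3 hydroxymethyl instead. The carbon skeleton of the insertion precursor and product is unchanged by this.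

11 ⇒ 10 ⇒ 9. The C3 hydroxymethyl goes back to the methyl ester and the trans ester to the cis ester. This makes the C3 configuration of the ring-forming step irrelevant; only C2 must be right. The demand is epimerisation through the ester enolate without β-elimination of the phenoxide, which would open the ring and erase C2.

9 ⇒ 8. The C2–C3 bond is cut and the dihydrofuran opened. One ring, one C–C bond and two stereocentres disappear, leaving an acyclic aryldiazoacetate whose ortho benzyloxy CH2 is the future C2. A check of 8 and 9 against the target confirms connectivity, the cis relationship in 9 and the R descriptor at C2; no structural correction is needed. The forward step must choose between two enantiotopic hydrogens and keep the carbenoid away from every other path.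

8 ⇒ 7 ⇒ 6. The diazo group is removed, then the aryl–CH2CO2Me bond is cut to an aryl bromide. The bromide has the substitution pattern of 3, so no allyl group and no oxidative degradation are needed; this saves about four steps over a Claisen/cleavage sequence. The coupling must tolerate an ortho alkoxy group and deliver the methyl ester.

6 ⇒ 5 ⇒ 4 ⇒ 3 + 2, and 2 ⇒ 1. The silyl ether, the alcohol oxidation level and the aryl O–CH2 ether bond are taken back. This ends at two commercial vanillin derivatives, 1 and 3. The only demand is alkylation of a hindered but acidic phenol.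

29 ⇒ 28 ⇒ 27 ⇒ 24 + 25. The silylene is removed, C9 is raised to the acyl level bearing an auxiliary, and the C7–C8 bond is cut as an aldol. C8 is benzylic and adjacent to a carbon that can be a carbonyl, so one aldol makes both arm centres and uses commercial 25. The lactone centre is too remote to help, so anti selectivity and absolute sense must come from the reagent; the imide must be enolised beside the lactone and the auxiliary removed without reducing the lactone.

24 ⇒ 22 ⇒ 21 ⇒ 20. The N–acyl bond, the tert-butyl ester and the aryl–CH2 bond are cut, the last by the same coupling as in 6 ⇒ 7. Both halves thus descend from 3 by the same logic. The zinc enolate must leave the lactone alone.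

20 ⇒ 19 ⇒ 18 ⇒ 17 ⇒ 15 + 16, and 15 ⇒ 3. The lactone acyl–oxygen bond is opened, CH2OH goes back to the ester, the two hydrogens at C4 and the benzylic carbon are removed, and the C=C bond is cut as a Stobbe condensation. This leaves the achiral aldehyde 15 and diester 16. The demands are enantioface selection in the hydrogenation and reduction of the ester but not the carboxylate.

## Other disconnections considered

Alternative 1: The ring A arm is cut at C8–C9 and at the benzylic C7–O bond. Forward, the (E)-stilbene A1 would take up two formaldehyde units under a confined chiral imidodiphosphorimidate acid and give the trans-1,3-dioxane A2.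
- In its favour: one catalytic step makes both arm centres and the C8–C9 bond, and delivers the diol already masked. Trans geometry follows from the (E)-alkene. A1 lies only about two steps from the bromo lactone series, against six steps (17–22) for the arm here. On step economy and on avoiding a stoichiometric auxiliary it is the better plan for the arm.
- Against it: both alkene carbons are benzylic to electron-rich rings, so the regiochemistry (oxygen to C7, carbon to C8) rests only on the pivalate damping ring A. Internal stilbenes are poorer Prins substrates than terminal styrenes. The methylene acetal normally needs strong acid to come off, exactly what the C7–O bond cannot stand.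
- Comparison: the Prins step proceeds through a polarised, cation-like transition state whose regiochemistry has to be won electronically. The carbenoid insertion is directed by geometry (1,5) and by the single activated C–H. Alternative 1 also leaves the dihydrofuran of ring B unsolved.

Alternative 2: Both C7–C8 bonds (arm and pre-dihydrofuran) are cut at once. Forward, the bis[(E)-γ-arylallyl boronate] A3 would add twice to 25 under a chiral phosphoric acid and give the bis(anti homoallylic alcohol) A4.
- In its favour: it uses the hidden twofold symmetry, makes four stereocentres in one operation, and gets the anti relationship from a chair transition state. That relative control is at least the equal of, and probably better than, the anti-aldol used here. The double reaction also amplifies enantiopurity of the major diastereomer. It would be shorter overall.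
- Against it: ring B must afterwards be closed with inversion at an electron-rich benzylic carbinol, where SN1 leakage threatens C2. The two arms differ only in a phenol protecting group, so chemoselection rests on that alone. Two vinyl groups must be ozonised beside four electron-rich arenes. A3 needs two allyl boronates installed on a base-sensitive lactone.
- Comparison: the insertion route makes the C2–O1 stereocentre directly and needs no late invertive closure, at the price of building the two units separately and of a longer sequence.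

Alternative 3: The lactone ring O–CH2 bond is cut (O1–C5 in lactone numbering, with C4 as the stereocentre). Forward, the 3-(arylmethyl)cyclobutanone A5 would undergo a desymmetrising Baeyer–Villiger oxidation to the lactone A6, which is the same compound as 20.
- In its favour: a catalytic step makes the lactone centre from an achiral ketone, with no pressure hydrogenation and no precious metal if a monooxygenase is used. In step count to this lactone it is about equal to steps 13–16.
- Against it: acid-catalysed peroxide oxidations of 3-benzylcyclobutanones usually give lower enantioselectivity than itaconate hydrogenation. Hydrogen peroxide meets an electron-rich arene. A5 itself needs a ketene cycloaddition and dechlorination.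
- Comparison: it addresses one of six stereocentres and is a possible replacement for steps 14–16, not for the key step. It could be combined with the chosen plan without changing anything after 20.

Key step: step 7

Assumption: Rh2(S-PTTL)4 (step 7) and the (R,R)-Et-DuPhos rhodium catalyst (step 15) are taken to induce in the sense written; each is equally available as its mirror image, which would be used instead, with nothing else changed, if the opposite sense were found.

## Route

Step 1
Reactants: 1 (4-benzyloxy-3-methoxyphenyl)methanol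
Product: 2 1-benzyloxy-4-(chloromethyl)-2-methoxybenzene
Conditions: SOCl2, CH2Cl2, 0 °C to rt; used crude
Reagents that add atoms: thionyl chloride, O=S(Cl)Cl
Why: Deoxychlorination of an electron-rich benzylic alcohol through its chlorosulfite; no stereocentre is involved and the labile chloride is carried on without purification.

Step 2
Reactants: 3 3-bromo-4-hydroxy-5-methoxybenzaldehyde (5-bromovanillin); 2 1-benzyloxy-4-(chloromethyl)-2-methoxybenzene
Product: 4 4-[(4-benzyloxy-3-methoxyphenyl)methoxy]-3-bromo-5-methoxybenzaldehyde
Conditions: K2CO3, KI (cat.), DMF, 60 °C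
Reagents that add atoms: none
Why: Williamson ether synthesis; the phenol of 3, acidified by the ortho bromine and the para formyl group, is alkylated by the activated benzylic chloride under iodide catalysis, and this oxygen and CH2 become O1 and C2 of the dihydrofuran.

Step 3
Reactants: 4 4-[(4-benzyloxy-3-methoxyphenyl)methoxy]-3-bromo-5-methoxybenzaldehyde
Product: 5 {4-[(4-benzyloxy-3-methoxyphenyl)methoxy]-3-bromo-5-methoxyphenyl}methanol
Conditions: NaBH4, THF/MeOH, 0 °C
Reagents that add atoms: none
Why: Borohydride reduction of the aryl aldehyde, needed because the zinc enolate of step 5 would add to a formyl group; aryl bromide and benzyl ethers are inert.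

Step 4
Reactants: 5 {4-[(4-benzyloxy-3-methoxyphenyl)methoxy]-3-bromo-5-methoxyphenyl}methanol
Product: 6 tert-butyldimethylsilyl ether of 5 (aryl bromide with CH2OSi(Me)2tBu)
Conditions: TBSCl, imidazole, CH2Cl2, rt
Reagents that add atoms: tert-butyldimethylsilyl chloride, CC(C)(C)[Si](C)(C)Cl
Why: Silylation of the primary alcohol so that the later carbenoid meets no O–H bond; the tert-butyldimethylsilyl group is used because this ether must be cleaved in step 11 beside a triisopropylsilyl ether.

Step 5
Reactants: 6 tert-butyldimethylsilyl ether of 5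
Product: 7 methyl 2-{2-[(4-benzyloxy-3-methoxyphenyl)methoxy]-5-[(tert-butyldimethylsilyloxy)methyl]-3-methoxyphenyl}acetate
Conditions: BrZnCH2CO2Me (from BrCH2CO2Me, Zn, THF), Pd2(dba)3 (2.5 mol %), XPhos (10 mol %), THF, 60 °C
Reagents that add atoms: (2-methoxy-2-oxoethyl)zinc bromide, COC(=O)C[Zn]Br
Why: Negishi coupling of a Reformatsky reagent (palladium-catalysed α-arylation of an ester zinc enolate): zerovalent palladium inserts into the C–Br bond, the weakly basic zinc enolate transmetalates without touching silyl or benzyl ethers, and the bulky biarylphosphine copes with the ortho alkoxy group.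

Step 6
Reactants: 7 methyl arylacetate from step 5
Product: 8 methyl 2-diazo-2-{2-[(4-benzyloxy-3-methoxyphenyl)methoxy]-5-[(tert-butyldimethylsilyloxy)methyl]-3-methoxyphenyl}acetate
Conditions: p-ABSA, DBU, MeCN, 0 °C to rt
Reagents that add atoms: 4-acetamidobenzenesulfonyl azide, CC(=O)Nc1ccc(cc1)S(=O)(=O)N=[N+]=[N-]
Why: Regitz diazo transfer; the arylacetate CH2 is acidic enough for DBU and the enolate attacks the terminal nitrogen of the sulfonyl azide, giving the donor–acceptor diazo ester with no other acidic site in the molecule.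

Step 7
Reactants: 8 methyl 2-diazo-2-{2-[(4-benzyloxy-3-methoxyphenyl)methoxy]-5-[(tert-butyldimethylsilyloxy)methyl]-3-methoxyphenyl}acetate
Product: 9 methyl (2R,3S)-2-(4-benzyloxy-3-methoxyphenyl)-5-[(tert-butyldimethylsilyloxy)methyl]-7-methoxy-2,3-dihydro-1-benzofuran-3-carboxylate (cis)
Conditions: Rh2(S-PTTL)4 (2 mol %), toluene, −60 °C
Reagents that add atoms: none
Why: The divalent rhodium dimer Rh2(S-PTTL)4, dirhodium tetrakis[N-phthaloyl-(S)-tert-leucinate], takes N2 from the diazo ester and forms a donor–acceptor carbenoid. Its electrophilic carbon engages the hydridic benzylic C–H of the ortho benzyloxy group in a concerted, asynchronous three-centre transition state, forming C2–C3 and releasing the catalyst. The closest known reaction type is the chiral dirhodium carboxylate-catalysed 1,5 C–H insertion of aryldiazoacetates into benzylic ethers to give cis-2-aryl-2,3-dihydrobenzofuran-3-carboxylates. The dihydrofuran closes in the 1,5-insertion mode, since the carbenoid carbon and the C–H carbon are five atoms apart and no activated C–H is available for a four- or six-membered ring. C2 is set by the ligand: the two benzylic hydrogens are enantiotopic and the pocket formed by the four phthalimido-tert-leucinate groups selects the one that leads to 2R. C3 is set by the transition-state geometry, which places ester and aryl cis under kinetic control; this is of no consequence because step 8 equilibrates C3. The step needs chemoselectivity for insertion over carbene dimerisation, aromatic cycloaddition and insertion elsewhere, and the substrate secures it because the only C–H within reach is activated by both the ether oxygen and an electron-rich aryl group. Low temperature in a non-coordinating solvent keeps the selective donor–acceptor carbenoid on this path.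

Step 8
Reactants: 9 cis ester from step 7
Product: 10 methyl (2R,3R)-2-(4-benzyloxy-3-methoxyphenyl)-5-[(tert-butyldimethylsilyloxy)methyl]-7-methoxy-2,3-dihydro-1-benzofuran-3-carboxylate (trans)
Conditions: NaOMe (0.3 equiv), MeOH, rt
Reagents that add atoms: none
Why: Base-mediated epimerisation through the ester enolate; only C3 carries an acidic hydrogen, the trans isomer with aryl and ester on opposite faces is the thermodynamic one, and C2 keeps its configuration.

Step 9
Reactants: 10 trans ester from step 8
Product: 11 [(2R,3S)-2-(4-benzyloxy-3-methoxyphenyl)-5-[(tert-butyldimethylsilyloxy)methyl]-7-methoxy-2,3-dihydro-1-benzofuran-3-yl]methanol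
Conditions: LiAlH4, THF, 0 °C
Reagents that add atoms: none
Why: Hydride reduction of the ester to the primary alcohol; silyl and benzyl ethers are inert at 0 °C and no stereocentre is touched (the C3 descriptor changes from R to S only through the priority rules).

Step 10
Reactants: 11 trans alcohol from step 9
Product: 12 triisopropylsilyl ether of 11 (C3–CH2OSi(iPr)3, C5–CH2OSi(Me)2tBu)
Conditions: TIPSCl, imidazole, DMF, rt
Reagents that add atoms: triisopropylsilyl chloride, CC(C)[Si](Cl)(C(C)C)C(C)C
Why: Silylation of the primary alcohol with the bulkier group, which removes the last acidic hydrogen of this half before the enolate alkylation and outlasts the benzylic silyl ether in step 11.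

Step 11
Reactants: 12 bis-silyl ether from step 10
Product: 13 [(2R,3S)-2-(4-benzyloxy-3-methoxyphenyl)-7-methoxy-3-[(triisopropylsilyloxy)methyl]-2,3-dihydro-1-benzofuran-5-yl]methanol
Conditions: PPTS, MeOH, rt
Reagents that add atoms: none
Why: Acid-catalysed methanolysis of a silyl ether; the primary tert-butyldimethylsilyl ether is cleaved far faster than the triisopropylsilyl ether, and pyridinium tosylate is too weak to ionise the C2–O1 bond.

Step 12
Reactants: 13 benzylic alcohol from step 11
Product: 14 {[(2R,3S)-2-(4-benzyloxy-3-methoxyphenyl)-5-(bromomethyl)-7-methoxy-2,3-dihydro-1-benzofuran-3-yl]methoxy}triisopropylsilane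
Conditions: CBr4, PPh3, CH2Cl2, 0 °C; used at once
Reagents that add atoms: carbon tetrabromide, BrC(Br)(Br)Br
Why: Appel reaction under neutral conditions; the alkoxyphosphonium ion is displaced by bromide at the primary benzylic carbon, and the reactive para-alkoxybenzyl bromide is used without storage.

Step 13
Reactants: 3 3-bromo-4-hydroxy-5-methoxybenzaldehyde
Product: 15 4-benzyloxy-3-bromo-5-methoxybenzaldehyde
Conditions: BnBr, K2CO3, DMF, rt
Reagents that add atoms: benzyl bromide, BrCc1ccccc1
Why: Williamson ether synthesis on the acidic phenol; the benzyl group protects the ring A phenol until the last step.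

Step 14
Reactants: 15 4-benzyloxy-3-bromo-5-methoxybenzaldehyde; 16 dimethyl succinate
Product: 17 (3E)-4-(4-benzyloxy-3-bromo-5-methoxyphenyl)-3-(methoxycarbonyl)but-3-enoic acid
Conditions: NaOMe, MeOH, reflux; then aq. HCl
Reagents that add atoms: none
Why: Stobbe condensation; the succinate enolate adds to the aldehyde, the aldolate lactonises and E1cB opening of the lactone gives the alkylidene half-ester, whose carboxylate drives the reaction and marks the two carboxyl groups as different.

Step 15
Reactants: 17 Stobbe half-ester from step 14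
Product: 18 (3S)-4-(4-benzyloxy-3-bromo-5-methoxyphenyl)-3-(methoxycarbonyl)butanoic acid
Conditions: [Rh(cod)((R,R)-Et-DuPhos)]BF4 (1 mol %), H2 (5 bar), NaOMe (10 mol %), MeOH, rt
Reagents that add atoms: none
Why: Rhodium–bisphosphine asymmetric hydrogenation of an itaconate-type half-ester; the carboxylate and the alkene chelate the cationic metal and the C2-symmetric ligand lets hydrogen reach one enantioface only, setting the S centre that becomes lactone C4, while the homogeneous catalyst leaves aryl bromide and benzyl ether alone.

Step 16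
Reactants: 18 (3S)-half-ester from step 15
Product: 20 (4S)-4-[(4-benzyloxy-3-bromo-5-methoxyphenyl)methyl]oxolan-2-one, via hydroxy acid 19 (not isolated)
Conditions: KOH (1 equiv), EtOH; CaCl2, NaBH4, −10 °C to rt; then 3 M HCl, 40 °C
Reagents that add atoms: none
Why: Chemoselective borohydride reduction: calcium borohydride reduces the methyl ester while the carboxylate is inert, and acidification lactonises the resulting hydroxy acid; the stereocentre is not enolised under these conditions.

Step 17
Reactants: 20 bromo lactone from step 16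
Product: 21 tert-butyl 2-(2-benzyloxy-3-methoxy-5-{[(3S)-5-oxooxolan-3-yl]methyl}phenyl)acetate
Conditions: BrZnCH2CO2tBu (from BrCH2CO2tBu, Zn, THF), Pd2(dba)3 (2.5 mol %), XPhos (10 mol %), THF, 60 °C
Reagents that add atoms: (2-tert-butoxy-2-oxoethyl)zinc bromide, CC(C)(C)OC(=O)C[Zn]Br
Why: The same Negishi coupling of a Reformatsky reagent as in step 5; the zinc enolate neither adds to nor enolises the lactone, and the tert-butyl ester can be removed later without hydroxide.

Step 18
Reactants: 21 tert-butyl ester from step 17
Product: 22 2-(2-benzyloxy-3-methoxy-5-{[(3S)-5-oxooxolan-3-yl]methyl}phenyl)acetic acid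
Conditions: TFA, CH2Cl2, 0 °C to rt
Reagents that add atoms: none
Why: Acidolysis of the tert-butyl ester through the tert-butyl cation (E1); the lactone and the aryl benzyl ether withstand brief exposure to trifluoroacetic acid and no benzylic C–O bond is yet present.

Step 19
Reactants: 22 arylacetic acid from step 18
Product: 24 (4S)-4-benzyl-3-[2-(2-benzyloxy-3-methoxy-5-{[(3S)-5-oxooxolan-3-yl]methyl}phenyl)acetyl]-1,3-oxazolidin-2-one, via mixed pivalic anhydride 23 (not isolated)
Conditions: PivCl, Et3N, THF, −20 °C; then (S)-4-benzyl-1,3-oxazolidin-2-one, LiCl, rt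
Reagents that add atoms: (S)-4-benzyl-1,3-oxazolidin-2-one, O=C1N[C@@H](Cc2ccccc2)CO1
Why: N-Acylation of the oxazolidinone through the mixed anhydride; the hindered pivaloyl carbonyl directs attack to the arylacetyl carbonyl, LiCl with Et3N activates the auxiliary, and the lactone is not affected.

Step 20
Reactants: 24 N-arylacetyl oxazolidinone from step 19; 25 4-benzyloxy-3-methoxybenzaldehyde
Product: 27 (4S)-4-benzyl-3-[(2R,3S)-3-(4-benzyloxy-3-methoxyphenyl)-2-(2-benzyloxy-3-methoxy-5-{[(3S)-5-oxooxolan-3-yl]methyl}phenyl)-3-hydroxypropanoyl]-1,3-oxazolidin-2-one, via trimethylsilyl ether 26 (not isolated)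
Conditions: MgCl2 (20 mol %), Et3N, TMSCl, EtOAc, rt; then 1 M HCl, THF, 0 °C
Reagents that add atoms: none
Why: Magnesium-catalysed direct anti-aldol reaction of an N-acyloxazolidinone: soft enolisation gives the magnesium-chelated (Z)-enolate of the imide only (the lactone is not enolised), the aldehyde attacks the face opposite the auxiliary benzyl group, which sets C8, and the boat-like transition state of this process gives the anti relationship that sets C7; silylation of the aldolate makes the addition irreversible.

Step 21
Reactants: 27 anti-aldol adduct from step 20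
Product: 28 (4S)-4-({4-benzyloxy-3-[(1S,2S)-1-(4-benzyloxy-3-methoxyphenyl)-1,3-dihydroxypropan-2-yl]-5-methoxyphenyl}methyl)oxolan-2-one
Conditions: NaBH4, THF/H2O, 0 °C to rt
Reagents that add atoms: none
Why: Reductive removal of the auxiliary; the exocyclic imide carbonyl, activated by the N-acyl carbamate and the neighbouring hydroxyl, is reduced by NaBH4 in wet THF much faster than the γ-lactone, and both arm centres are untouched.

Step 22
Reactants: 28 diol from step 21
Product: 29 (4S)-4-({4-benzyloxy-3-[(4S,5S)-4-(4-benzyloxy-3-methoxyphenyl)-2,2-di-tert-butyl-1,3,2-dioxasilinan-5-yl]-5-methoxyphenyl}methyl)oxolan-2-one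
Conditions: tBu2Si(OTf)2, 2,6-lutidine, CH2Cl2, 0 °C
Reagents that add atoms: di-tert-butylsilyl bis(trifluoromethanesulfonate), CC(C)(C)[Si](OS(=O)(=O)C(F)(F)F)(OS(=O)(=O)C(F)(F)F)C(C)(C)C
Why: Silylene protection of the 1,3-diol in one step as a six-membered ring with both aryl groups equatorial; the group is stable to amide bases and leaves with fluoride, so no acid is needed at the end.

Step 23
Reactants: 29 silylene lactone from step 22; 14 benzylic bromide from step 12
Product: 30 fully protected coupling product: (3S,4S)-lactone bearing the ring A benzyl group of 29 at C4 and the ring B benzyl group of 14 at C3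
Conditions: LiN(SiMe3)2, THF, −78 °C; then 14, DMPU, −78 to −30 °C
Reagents that add atoms: none
Why: Alkylation of the lactone lithium enolate; the benzylic bromide approaches the enolate face anti to the C4 benzyl substituent, giving the trans (3S,4S) lactone as in the classical dibenzylbutyrolactone synthesis, and neither partner carries another acidic hydrogen.

Step 24
Reactants: 30 fully protected coupling product
Product: 31 tri-O-benzyl ether of the target (three phenols benzylated, all four hydroxyl groups free)
Conditions: HF·pyridine, pyridine, THF, 0 °C to rt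
Reagents that add atoms: none
Why: Fluoride-driven cleavage of the silylene and the triisopropylsilyl ether; the buffered medium is neither acidic enough to ionise C7–O or C2–O1 nor basic enough to open the lactone, and the capped phenols cannot form quinone methides.

Step 25
Reactants: 31 tri-O-benzyl ether of the target
Product: 32 (3S,4S)-4-({4-hydroxy-3-[(1S,2S)-1,3-dihydroxy-1-(4-hydroxy-3-methoxyphenyl)propan-2-yl]-5-methoxyphenyl}methyl)-3-{[(2R,3S)-2-(4-hydroxy-3-methoxyphenyl)-3-(hydroxymethyl)-7-methoxy-2,3-dihydro-1-benzofuran-5-yl]methyl}oxolan-2-one (CNP0199264.1)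
Conditions: H2 (1 atm), Pd/C (10 %), EtOAc/EtOH, rt
Reagents that add atoms: none
Why: Catalytic hydrogenolysis of three phenolic benzyl ethers under neutral conditions; these cleave much faster than the free benzylic C7–OH or the cyclic benzylic ether C2–O1, so the reaction should be stopped when hydrogen uptake for three benzyl groups is complete.

## Compound list

1 | (4-benzyloxy-3-methoxyphenyl)methanol | OCc1ccc(OCc2ccccc2)c(OC)c1 | starting material
2 | 1-benzyloxy-4-(chloromethyl)-2-methoxybenzene | ClCc1ccc(OCc2ccccc2)c(OC)c1 | intermediate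
3 | 3-bromo-4-hydroxy-5-methoxybenzaldehyde | COc1cc(C=O)cc(Br)c1O | starting material
4 | 4-[(4-benzyloxy-3-methoxyphenyl)methoxy]-3-bromo-5-methoxybenzaldehyde | COc1cc(C=O)cc(Br)c1OCc1ccc(OCc2ccccc2)c(OC)c1 | intermediate
5 | {4-[(4-benzyloxy-3-methoxyphenyl)methoxy]-3-bromo-5-methoxyphenyl}methanol | COc1cc(CO)cc(Br)c1OCc1ccc(OCc2ccccc2)c(OC)c1 | intermediate
6 | tert-butyldimethylsilyl ether of 5 | COc1cc(CO[Si](C)(C)C(C)(C)C)cc(Br)c1OCc1ccc(OCc2ccccc2)c(OC)c1 | intermediate
7 | methyl 2-{2-[(4-benzyloxy-3-methoxyphenyl)methoxy]-5-[(tert-butyldimethylsilyloxy)methyl]-3-methoxyphenyl}acetate | COC(=O)Cc1cc(CO[Si](C)(C)C(C)(C)C)cc(OC)c1OCc1ccc(OCc2ccccc2)c(OC)c1 | intermediate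
8 | methyl 2-diazo-2-{2-[(4-benzyloxy-3-methoxyphenyl)methoxy]-5-[(tert-butyldimethylsilyloxy)methyl]-3-methoxyphenyl}acetate | COC(=O)C(=[N+]=[N-])c1cc(CO[Si](C)(C)C(C)(C)C)cc(OC)c1OCc1ccc(OCc2ccccc2)c(OC)c1 | intermediate
9 | methyl (2R,3S)-2-(4-benzyloxy-3-methoxyphenyl)-5-[(tert-butyldimethylsilyloxy)methyl]-7-methoxy-2,3-dihydro-1-benzofuran-3-carboxylate (cis) | CC(C)(C)[Si](C)(C)OCc1cc(OC)c2c(c1)[C@H](C(=O)OC)[C@H](c1ccc(OCc3ccccc3)c(OC)c1)O2 | intermediate
10 | methyl (2R,3R)-2-(4-benzyloxy-3-methoxyphenyl)-5-[(tert-butyldimethylsilyloxy)methyl]-7-methoxy-2,3-dihydro-1-benzofuran-3-carboxylate (trans) | CC(C)(C)[Si](C)(C)OCc1cc(OC)c2c(c1)[C@@H](C(=O)OC)[C@H](c1ccc(OCc3ccccc3)c(OC)c1)O2 | intermediate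
11 | [(2R,3S)-2-(4-benzyloxy-3-methoxyphenyl)-5-[(tert-butyldimethylsilyloxy)methyl]-7-methoxy-2,3-dihydro-1-benzofuran-3-yl]methanol | CC(C)(C)[Si](C)(C)OCc1cc(OC)c2c(c1)[C@@H](CO)[C@H](c1ccc(OCc3ccccc3)c(OC)c1)O2 | intermediate
12 | triisopropylsilyl ether of 11 | CC(C)(C)[Si](C)(C)OCc1cc(OC)c2c(c1)[C@@H](CO[Si](C(C)C)(C(C)C)C(C)C)[C@H](c1ccc(OCc3ccccc3)c(OC)c1)O2 | intermediate
13 | [(2R,3S)-2-(4-benzyloxy-3-methoxyphenyl)-7-methoxy-3-[(triisopropylsilyloxy)methyl]-2,3-dihydro-1-benzofuran-5-yl]methanol | OCc1cc(OC)c2c(c1)[C@@H](CO[Si](C(C)C)(C(C)C)C(C)C)[C@H](c1ccc(OCc3ccccc3)c(OC)c1)O2 | intermediate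
14 | {[(2R,3S)-2-(4-benzyloxy-3-methoxyphenyl)-5-(bromomethyl)-7-methoxy-2,3-dihydro-1-benzofuran-3-yl]methoxy}triisopropylsilane | BrCc1cc(OC)c2c(c1)[C@@H](CO[Si](C(C)C)(C(C)C)C(C)C)[C@H](c1ccc(OCc3ccccc3)c(OC)c1)O2 | intermediate
15 | 4-benzyloxy-3-bromo-5-methoxybenzaldehyde | COc1cc(C=O)cc(Br)c1OCc1ccccc1 | intermediate
16 | dimethyl succinate | COC(=O)CCC(=O)OC | starting material
17 | (3E)-4-(4-benzyloxy-3-bromo-5-methoxyphenyl)-3-(methoxycarbonyl)but-3-enoic acid | COC(=O)/C(CC(=O)O)=C/c1cc(OC)c(OCc2ccccc2)c(Br)c1 | intermediate
18 | (3S)-4-(4-benzyloxy-3-bromo-5-methoxyphenyl)-3-(methoxycarbonyl)butanoic acid | COC(=O)[C@@H](Cc1cc(OC)c(OCc2ccccc2)c(Br)c1)CC(=O)O | intermediate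
19 | (3S)-4-(4-benzyloxy-3-bromo-5-methoxyphenyl)-3-(hydroxymethyl)butanoic acid (present as its salt) | OC[C@@H](Cc1cc(OC)c(OCc2ccccc2)c(Br)c1)CC(=O)O | intermediate
20 | (4S)-4-[(4-benzyloxy-3-bromo-5-methoxyphenyl)methyl]oxolan-2-one | COc1cc(C[C@@H]2COC(=O)C2)cc(Br)c1OCc1ccccc1 | intermediate
21 | tert-butyl 2-(2-benzyloxy-3-methoxy-5-{[(3S)-5-oxooxolan-3-yl]methyl}phenyl)acetate | COc1cc(C[C@@H]2COC(=O)C2)cc(CC(=O)OC(C)(C)C)c1OCc1ccccc1 | intermediate
22 | 2-(2-benzyloxy-3-methoxy-5-{[(3S)-5-oxooxolan-3-yl]methyl}phenyl)acetic acid | COc1cc(C[C@@H]2COC(=O)C2)cc(CC(=O)O)c1OCc1ccccc1 | intermediate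
23 | mixed anhydride of 22 with pivalic acid | COc1cc(C[C@@H]2COC(=O)C2)cc(CC(=O)OC(=O)C(C)(C)C)c1OCc1ccccc1 | intermediate
24 | (4S)-4-benzyl-3-[2-(2-benzyloxy-3-methoxy-5-{[(3S)-5-oxooxolan-3-yl]methyl}phenyl)acetyl]-1,3-oxazolidin-2-one | COc1cc(C[C@@H]2COC(=O)C2)cc(CC(=O)N3[C@@H](Cc4ccccc4)COC3=O)c1OCc1ccccc1 | intermediate
25 | 4-benzyloxy-3-methoxybenzaldehyde | COc1cc(C=O)ccc1OCc1ccccc1 | starting material
26 | trimethylsilyl ether of 27 | COc1cc([C@@H](O[Si](C)(C)C)[C@H](C(=O)N2[C@@H](Cc3ccccc3)COC2=O)c4cc(C[C@@H]5COC(=O)C5)cc(OC)c4OCc6ccccc6)ccc1OCc7ccccc7 | intermediate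
27 | (4S)-4-benzyl-3-[(2R,3S)-3-(4-benzyloxy-3-methoxyphenyl)-2-(2-benzyloxy-3-methoxy-5-{[(3S)-5-oxooxolan-3-yl]methyl}phenyl)-3-hydroxypropanoyl]-1,3-oxazolidin-2-one | COc1cc([C@@H](O)[C@H](C(=O)N2[C@@H](Cc3ccccc3)COC2=O)c4cc(C[C@@H]5COC(=O)C5)cc(OC)c4OCc6ccccc6)ccc1OCc7ccccc7 | intermediate
28 | (4S)-4-({4-benzyloxy-3-[(1S,2S)-1-(4-benzyloxy-3-methoxyphenyl)-1,3-dihydroxypropan-2-yl]-5-methoxyphenyl}methyl)oxolan-2-one | COc1cc([C@@H](O)[C@H](CO)c2cc(C[C@@H]3COC(=O)C3)cc(OC)c2OCc2ccccc2)ccc1OCc1ccccc1 | intermediate
29 | (4S)-4-({4-benzyloxy-3-[(4S,5S)-4-(4-benzyloxy-3-methoxyphenyl)-2,2-di-tert-butyl-1,3,2-dioxasilinan-5-yl]-5-methoxyphenyl}methyl)oxolan-2-one | COc1cc([C@H]2O[Si](C(C)(C)C)(C(C)(C)C)OC[C@@H]2c2cc(C[C@@H]3COC(=O)C3)cc(OC)c2OCc2ccccc2)ccc1OCc1ccccc1 | intermediate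
30 | (3S,4S)-4-({4-benzyloxy-3-[(4S,5S)-4-(4-benzyloxy-3-methoxyphenyl)-2,2-di-tert-butyl-1,3,2-dioxasilinan-5-yl]-5-methoxyphenyl}methyl)-3-{[(2R,3S)-2-(4-benzyloxy-3-methoxyphenyl)-7-methoxy-3-[(triisopropylsilyloxy)methyl]-2,3-dihydro-1-benzofuran-5-yl]methyl}oxolan-2-one | COc1cc([C@H]2O[Si](C(C)(C)C)(C(C)(C)C)OC[C@@H]2c2cc(C[C@@H]3COC(=O)[C@H]3Cc3cc(OC)c4c(c3)[C@@H](CO[Si](C(C)C)(C(C)C)C(C)C)[C@H](c3ccc(OCc5ccccc5)c(OC)c3)O4)cc(OC)c2OCc2ccccc2)ccc1OCc1ccccc1 | intermediate
31 | (3S,4S)-4-({4-benzyloxy-3-[(1S,2S)-1-(4-benzyloxy-3-methoxyphenyl)-1,3-dihydroxypropan-2-yl]-5-methoxyphenyl}methyl)-3-{[(2R,3S)-2-(4-benzyloxy-3-methoxyphenyl)-3-(hydroxymethyl)-7-methoxy-2,3-dihydro-1-benzofuran-5-yl]methyl}oxolan-2-one | COc1cc([C@@H](O)[C@H](CO)c2cc(C[C@@H]3COC(=O)[C@H]3Cc3cc(OC)c4c(c3)[C@@H](CO)[C@H](c3ccc(OCc5ccccc5)c(OC)c3)O4)cc(OC)c2OCc2ccccc2)ccc1OCc1ccccc1 | intermediate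
32 | (3S,4S)-4-({4-hydroxy-3-[(1S,2S)-1,3-dihydroxy-1-(4-hydroxy-3-methoxyphenyl)propan-2-yl]-5-methoxyphenyl}methyl)-3-{[(2R,3S)-2-(4-hydroxy-3-methoxyphenyl)-3-(hydroxymethyl)-7-methoxy-2,3-dihydro-1-benzofuran-5-yl]methyl}oxolan-2-one | COc1cc([C@@H](O)[C@H](CO)c2cc(C[C@@H]3COC(=O)[C@H]3Cc3cc(OC)c4c(c3)[C@@H](CO)[C@H](c3ccc(O)c(OC)c3)O4)cc(OC)c2O)ccc1O | target

## Step count and least certain steps

Total: 25 steps. Longest linear sequence: 15 steps (steps 1–12, then 23–25, counted from 1); the ring A branch from 3 runs 13 steps (13–25).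

Step 7 (key step). The most likely failure is incomplete discrimination between the two enantiotopic benzylic hydrogens on this more electron-rich, 3-methoxy-substituted substrate; a lesser risk is diversion of the carbenoid into cycloaddition with the electron-rich benzyl ring or into dimerisation. Fallback, replacing catalyst-only control by separation on a covalent auxiliary: it sets out from 10 and returns at 11. Ester 10 is saponified (LiOH, THF/MeOH/H2O, rt) to the trans acid F1. This is activated as the mixed pivalic anhydride F2 (PivCl, Et3N, THF, −20 °C; not isolated) and used to acylate (S)-4-benzyl-1,3-oxazolidin-2-one (LiCl, rt), giving the imide F3. F3 is separated by chromatography from the diastereomeric imide F4, which derives from the minor enantiomer. LiBH4 (THF, 0 °C) then reduces F3 directly to 11.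

Step 20. The stabilised α-aryl enolate and the electron-rich aldehyde make the aldol addition easily reversible, so anti selectivity and facial selectivity may erode, and retro-aldol cleavage may set in during removal of the silyl group. Fallback by allylboration, which draws the anti relationship from a chair transition state: it sets out from 20, returns at 28 and bypasses steps 17–21. Stille coupling of 20 with (E)-3-(tributylstannyl)prop-2-en-1-ol (Pd(PPh3)4, toluene, 90 °C) gives the cinnamyl alcohol F5. Palladium-catalysed borylation with B2pin2 ([Pd(MeCN)4](BF4)2, DMSO/MeOH) gives the (E)-allyl boronate F6. Addition of F6 to 25 under a chiral BINOL-derived phosphoric acid (TRIP, the antipode that gives the 1S carbinol, toluene, −30 °C) gives the anti homoallylic alcohol F7. Ozonolysis (O3, CH2Cl2/MeOH, −78 °C) leads to the hydroxy aldehyde F8 (not isolated), which NaBH4 reduces in the same flask to 28.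

Step 21. Chemoselectivity may be lost through hydride attack on the γ-lactone or through base-induced retro-aldol cleavage before reduction. Fallback by hydrolysis and acid-selective reduction: it sets out from 27 and returns at 28. LiOH/H2O2 (THF/H2O, 0 °C, then Na2SO3 and acidification) removes the auxiliary and gives the hydroxy acid F9. BH3·SMe2 (THF, 0 °C) then reduces the carboxylic acid in the presence of the lactone to 28.

Step 5 (the same reaction serves in step 17). Oxidative addition into the hindered, electron-rich C–Br bond may be slow, so that protonation or homocoupling of the zinc enolate overtakes the cross-coupling. Fallback by malonate arylation: it sets out from 6 and returns at 7. Palladium-catalysed arylation of dimethyl malonate (Pd(OAc)2, P(tBu)3·HBF4, K3PO4, toluene, 80 °C) gives the aryl malonate F10. Krapcho demethoxycarbonylation (LiCl, wet DMSO, 130 °C) gives 7.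

Step 25. Over-reduction may occur: hydrogenolysis of the free benzylic C7–OH or of the C2–O1 bond once the benzyl ethers are gone. Fallback by reversing the last two operations, so that the benzylic oxygen at C7 is still silylated during hydrogenation: it sets out from 30 and returns at 32. Hydrogenolysis of 30 (H2, Pd/C, EtOAc, rt) gives the silyl-protected triphenol F11. HF·pyridine (pyridine, THF, 0 °C to rt) then releases 32.

## Further compounds

F1 | step 7 | (2R,3R)-2-(4-benzyloxy-3-methoxyphenyl)-5-[(tert-butyldimethylsilyloxy)methyl]-7-methoxy-2,3-dihydro-1-benzofuran-3-carboxylic acid | CC(C)(C)[Si](C)(C)OCc1cc(OC)c2c(c1)[C@@H](C(=O)O)[C@H](c1ccc(OCc3ccccc3)c(OC)c1)O2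
F2 | step 7 | mixed anhydride of F1 with pivalic acid | CC(C)(C)[Si](C)(C)OCc1cc(OC)c2c(c1)[C@@H](C(=O)OC(=O)C(C)(C)C)[C@H](c1ccc(OCc3ccccc3)c(OC)c1)O2
F3 | step 7 | (4S)-4-benzyl-3-{[(2R,3R)-2-(4-benzyloxy-3-methoxyphenyl)-5-[(tert-butyldimethylsilyloxy)methyl]-7-methoxy-2,3-dihydro-1-benzofuran-3-yl]carbonyl}-1,3-oxazolidin-2-one | CC(C)(C)[Si](C)(C)OCc1cc(OC)c2c(c1)[C@@H](C(=O)N1[C@@H](Cc3ccccc3)COC1=O)[C@H](c1ccc(OCc3ccccc3)c(OC)c1)O2
F4 | step 7 | (4S)-4-benzyl-3-{[(2S,3S)-2-(4-benzyloxy-3-methoxyphenyl)-5-[(tert-butyldimethylsilyloxy)methyl]-7-methoxy-2,3-dihydro-1-benzofuran-3-yl]carbonyl}-1,3-oxazolidin-2-one | CC(C)(C)[Si](C)(C)OCc1cc(OC)c2c(c1)[C@H](C(=O)N1[C@@H](Cc3ccccc3)COC1=O)[C@@H](c1ccc(OCc3ccccc3)c(OC)c1)O2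
F5 | step 20 | (4S)-4-({4-benzyloxy-3-[(1E)-3-hydroxyprop-1-en-1-yl]-5-methoxyphenyl}methyl)oxolan-2-one | COc1cc(C[C@@H]2COC(=O)C2)cc(/C=C/CO)c1OCc1ccccc1
F6 | step 20 | (4S)-4-({4-benzyloxy-3-methoxy-5-[(1E)-3-(4,4,5,5-tetramethyl-1,3,2-dioxaborolan-2-yl)prop-1-en-1-yl]phenyl}methyl)oxolan-2-one | COc1cc(C[C@@H]2COC(=O)C2)cc(/C=C/CB2OC(C)(C)C(C)(C)O2)c1OCc1ccccc1
F7 | step 20 | (4S)-4-({4-benzyloxy-3-[(1S,2R)-1-(4-benzyloxy-3-methoxyphenyl)-1-hydroxybut-3-en-2-yl]-5-methoxyphenyl}methyl)oxolan-2-one | COc1cc([C@@H](O)[C@H](C=C)c2cc(C[C@@H]3COC(=O)C3)cc(OC)c2OCc2ccccc2)ccc1OCc1ccccc1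
F8 | step 20 | (2R,3S)-3-(4-benzyloxy-3-methoxyphenyl)-2-(2-benzyloxy-3-methoxy-5-{[(3S)-5-oxooxolan-3-yl]methyl}phenyl)-3-hydroxypropanal | COc1cc([C@@H](O)[C@H](C=O)c2cc(C[C@@H]3COC(=O)C3)cc(OC)c2OCc2ccccc2)ccc1OCc1ccccc1
F9 | step 21 | (2R,3S)-3-(4-benzyloxy-3-methoxyphenyl)-2-(2-benzyloxy-3-methoxy-5-{[(3S)-5-oxooxolan-3-yl]methyl}phenyl)-3-hydroxypropanoic acid | COc1cc([C@@H](O)[C@H](C(=O)O)c2cc(C[C@@H]3COC(=O)C3)cc(OC)c2OCc2ccccc2)ccc1OCc1ccccc1
F10 | step 5 | dimethyl 2-{2-[(4-benzyloxy-3-methoxyphenyl)methoxy]-5-[(tert-butyldimethylsilyloxy)methyl]-3-methoxyphenyl}propanedioate | COC(=O)C(C(=O)OC)c1cc(CO[Si](C)(C)C(C)(C)C)cc(OC)c1OCc1ccc(OCc2ccccc2)c(OC)c1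
F11 | step 25 | (3S,4S)-4-({3-[(4S,5S)-2,2-di-tert-butyl-4-(4-hydroxy-3-methoxyphenyl)-1,3,2-dioxasilinan-5-yl]-4-hydroxy-5-methoxyphenyl}methyl)-3-{[(2R,3S)-2-(4-hydroxy-3-methoxyphenyl)-7-methoxy-3-[(triisopropylsilyloxy)methyl]-2,3-dihydro-1-benzofuran-5-yl]methyl}oxolan-2-one | COc1cc([C@H]2O[Si](C(C)(C)C)(C(C)(C)C)OC[C@@H]2c2cc(C[C@@H]3COC(=O)[C@H]3Cc3cc(OC)c4c(c3)[C@@H](CO[Si](C(C)C)(C(C)C)C(C)C)[C@H](c3ccc(O)c(OC)c3)O4)cc(OC)c2O)ccc1O
A1 | alternative 1 | (4S)-4-({3-[(E)-2-(4-benzyloxy-3-methoxyphenyl)ethenyl]-5-methoxy-4-(pivaloyloxy)phenyl}methyl)oxolan-2-one | COc1cc(C[C@@H]2COC(=O)C2)cc(/C=C/c2ccc(OCc3ccccc3)c(OC)c2)c1OC(=O)C(C)(C)C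
A2 | alternative 1 | lactone bearing the trans-(4S,5S)-4-(4-benzyloxy-3-methoxyphenyl)-1,3-dioxan-5-yl group and a pivalate on ring A | COc1cc(C[C@@H]2COC(=O)C2)cc([C@H]2COCO[C@@H]2c2ccc(OCc3ccccc3)c(OC)c2)c1OC(=O)C(C)(C)C
A3 | alternative 2 | (3S,4S)-lactone bearing an (E)-3-(pinacolboryl)prop-1-enyl group on ring A (O-benzyl) and on ring B (O-triisopropylsilyl) | COc1cc(C[C@@H]2COC(=O)[C@H]2Cc2cc(OC)c(O[Si](C(C)C)(C(C)C)C(C)C)c(/C=C/CB3OC(C)(C)C(C)(C)O3)c2)cc(/C=C/CB2OC(C)(C)C(C)(C)O2)c1OCc1ccccc1
A4 | alternative 2 | (3S,4S)-lactone bis(anti homoallylic alcohol) carrying both arms with vinyl in place of CH2OH | COc1cc([C@@H](O)[C@H](C=C)c2cc(C[C@@H]3COC(=O)[C@H]3Cc3cc(OC)c(O[Si](C(C)C)(C(C)C)C(C)C)c(c3)[C@@H](C=C)[C@H](O)c3ccc(OCc4ccccc4)c(OC)c3)cc(OC)c2OCc2ccccc2)ccc1OCc1ccccc1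
A5 | alternative 3 | 3-[(4-benzyloxy-3-bromo-5-methoxyphenyl)methyl]cyclobutan-1-one | COc1cc(CC2CC(=O)C2)cc(Br)c1OCc1ccccc1
A6 | alternative 3 | (4S)-4-[(4-benzyloxy-3-bromo-5-methoxyphenyl)methyl]oxolan-2-one (identical with 20) | COc1cc(C[C@@H]2COC(=O)C2)cc(Br)c1OCc1ccccc1
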